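**Plan**

- Cuts: the two primary silyl ethers, the lactone bond O8–C12 and the C6 ester come off first. The ten-membered ring is then opened at C6–C7 by a retro-[2,3]-Wittig shift to a 13-membered cyclic ether with its oxygen between C6 and C13. That ether is cut at O–C13, and the chain at C7–C11, C1=C10 and C4=C5.
- Enabling feature: C6(O)–C7–C11(=C13H2) is a homoallylic alcohol whose carbinol carbon C6 is also allylic to the ring alkene C4=C5, with C7 next to the lactone carbinol C8. This is exactly what a [2,3]-Wittig shift across the ring bond C6–C7 leaves behind.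
- Forward: C4–C5 and C10–C1 are joined by two lactone aldol/dehydration sequences and C7–C11 by a Morita–Baylis–Hillman reaction. The 13-membered ether ring is closed at O–C13 and contracted to the cyclodecadiene, and the γ-lactone ring is closed last at O8–C12.
- Stereochemistry: C8 is bought in (S)-5-(trityloxymethyl)butyrolactone. C6 and C7 are created together in the ring contraction (syn from the ring-cis C7=C11 alkene, absolute sense relayed from C8). The ring-cis C1=C10 and C4=C5 alkenes come from two E-alkylidene lactones, the C7=C11 geometry from a Z-selective SN2' bromination, and the tiglate geometry from tiglic acid.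

Key step: step 20

Remark: germacrane numbering is used throughout, with C12 the lactone carbonyl carbon, C13 the exocyclic methylene carbon, C14 the CH2O carbon on C10 and C15 the CH2O carbon on C4. "Ring-cis" means the two ring bonds are cis on the alkene (the CIP descriptor of these alkenes is E because the CH2O branch outranks the ring CH2). Lactone 12 is taken as a catalogue compound.

**Route**

Step 1
Reactants: 1 (Z)-but-2-ene-1,4-diol
Product: 2 (Z)-1,4-bis(4-methoxybenzyloxy)but-2-ene
Conditions: NaH, PMBCl, Bu4NI (cat.), THF/DMF, 0 °C → rt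
Reagents that add atoms: 4-methoxybenzyl chloride, COc1ccc(CCl)cc1
Why: Double Williamson etherification of a primary allylic diol with a benzylic chloride is routine and leaves the Z alkene untouched.

Step 2
Reactants: 2 (Z)-1,4-bis(4-methoxybenzyloxy)but-2-ene
Product: 4 2-(4-methoxybenzyloxy)acetaldehyde, via ozonide 3 (not isolated)
Conditions: O3, CH2Cl2, −78 °C (Sudan III end point); then PPh3, −78 °C → rt
Reagents that add atoms: ozone, [O-][O+]=O
Why: Ozonolysis of the symmetrical alkene through the secondary ozonide and reductive work-up should give two molecules of the α-alkoxy aldehyde, the dye end point sparing the anisyl rings.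

Step 3
Reactants: 5 δ-valerolactone; 4 2-(4-methoxybenzyloxy)acetaldehyde
Product: 7 β-hydroxy lactone (aldol adduct), via lithium enolate 6 (not isolated)
Conditions: LDA, THF, −78 °C; then 4, −78 °C; aq NH4Cl
Reagents that add atoms: none
Why: The kinetically formed lithium enolate of the lactone adds to the unhindered aldehyde faster than it self-condenses (lactone aldol addition), and the two new stereocentres are removed in step 4 so need no control.

Step 4
Reactants: 7 β-hydroxy lactone
Product: 9 (E)-3-[2-(4-methoxybenzyloxy)ethylidene]tetrahydro-2H-pyran-2-one, via mesylate 8 (not isolated)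
Conditions: MsCl, Et3N, CH2Cl2, 0 °C; then DBU, 0 °C → rt
Reagents that add atoms: none
Why: Mesylation and DBU-promoted E1cB elimination through the lactone enolate give the conjugated exocyclic alkene under thermodynamic control, which places C6 trans to the carbonyl and so fixes the ring-cis C4=C5 geometry.

Step 5
Reactants: 9 E-alkylidene valerolactone
Product: 10 methyl (2E)-2-(3-hydroxypropyl)-4-(4-methoxybenzyloxy)but-2-enoate
Conditions: K2CO3 (0.2 equiv), MeOH, 0 °C; pH 7 buffer, concentration without heating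
Reagents that add atoms: methanol, CO
Why: Base-catalysed transesterification in a large excess of methanol opens the six-membered lactone without touching the trisubstituted alkene, and cold neutralisation keeps the hydroxy ester from closing again.

Step 6
Reactants: 10 hydroxy ester
Product: 11 methyl (2E)-4-(4-methoxybenzyloxy)-2-(3-oxopropyl)but-2-enoate
Conditions: TEMPO (0.1 equiv), PhI(OAc)2, CH2Cl2, rt
Reagents that add atoms: none
Why: Oxoammonium (TEMPO) oxidation of a primary alcohol stops at the aldehyde and tolerates the enoate and the PMB ether.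

Step 7
Reactants: 12 (S)-5-(trityloxymethyl)dihydrofuran-2(3H)-one; 11 aldehyde ester
Product: 14 β-hydroxy butyrolactone (aldol adduct), via lithium enolate 13 (not isolated)
Conditions: LDA, THF, −78 °C; then 11, −78 °C; aq NH4Cl
Reagents that add atoms: none
Why: The lactone enolate adds to the aldehyde far faster than to the hindered conjugated ester at −78 °C (aldol addition); C8 is not involved and the two new centres disappear in step 8.

Step 8
Reactants: 14 β-hydroxy butyrolactone
Product: 16 E-alkylidene butyrolactone, via mesylate 15 (not isolated)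
Conditions: MsCl, Et3N, CH2Cl2, 0 °C; then DBU, rt
Reagents that add atoms: none
Why: The same mesylation/E1cB sequence as in step 4 gives the thermodynamic E-alkylidene lactone, with C2 trans to the carbonyl C14, which is the ring-cis C1=C10 geometry.

Step 9
Reactants: 16 E-alkylidene butyrolactone
Product: 17 triol (C8, C14 and C15 hydroxyls free)
Conditions: DIBAL-H (excess), CH2Cl2, −78 → 0 °C; Rochelle salt
Reagents that add atoms: none
Why: DIBAL-H reduces conjugated esters and lactones by 1,2-addition, so both carbonyls should go to the allylic alcohols without conjugate reduction and without loss of the trityl or PMB ether.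

Step 10
Reactants: 17 triol
Product: 18 C14,C15 bis-TBDPS ether
Conditions: TBDPSCl (2.1 equiv), imidazole, CH2Cl2, 0 °C
Reagents that add atoms: tert-butyl(chloro)diphenylsilane, CC(C)(C)[Si](Cl)(c1ccccc1)c1ccccc1
Why: The bulky silyl chloride reacts with the two unhindered primary allylic alcohols much faster than with the secondary C8 alcohol next to the trityloxymethyl group.

Step 11
Reactants: 18 bis-TBDPS ether
Product: 19 C8 TBS ether
Conditions: TBSCl, imidazole, DMAP (cat.), DMF, rt → 40 °C
Reagents that add atoms: tert-butyl(chloro)dimethylsilane, CC(C)(C)[Si](C)(C)Cl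
Why: Standard silylation of the remaining secondary alcohol under non-acidic conditions keeps the acid-labile trityl ether.

Step 12
Reactants: 19 C8 TBS ether
Product: 20 C7 primary alcohol
Conditions: CSA (0.1 equiv), MeOH/CH2Cl2 (1:3), 0 °C; Et3N quench
Reagents that add atoms: none
Why: The trityl ether ionises in mildly acidic methanol far faster than a secondary TBS, a primary TBDPS or a PMB ether is cleaved, and the cation is trapped as methyl trityl ether.

Step 13
Reactants: 20 C7 primary alcohol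
Product: 21 α-silyloxy aldehyde
Conditions: TEMPO (0.1 equiv), PhI(OAc)2, CH2Cl2, rt
Reagents that add atoms: none
Why: The nearly neutral TEMPO oxidation should give the α-silyloxy aldehyde without epimerising C8.

Step 14
Reactants: 21 α-silyloxy aldehyde; 22 methyl acrylate
Product: 23 Morita–Baylis–Hillman adduct (C7 carbinol as a mixture)
Conditions: methyl acrylate (excess, as solvent), DABCO (1 equiv), MeOH (cat.), rt
Reagents that add atoms: none
Why: In the Morita–Baylis–Hillman reaction the amine-activated acrylate adds through its α-carbon to the inductively activated α-oxygenated aldehyde; the configuration of the new carbinol is irrelevant because C7 becomes sp2 in step 15.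

Step 15
Reactants: 23 Morita–Baylis–Hillman adduct
Product: 24 Z-allylic bromide ester
Conditions: NBS, Me2S, CH2Cl2, 0 °C → rt
Reagents that add atoms: N-bromosuccinimide, O=C1CCC(=O)N1Br
Why: Corey–Kim-type activation of the hydroxyl and SN2' attack of bromide on the methylene carbon give the trisubstituted 2-(bromomethyl)enoate with C8 trans to the ester (Z), the usual outcome for such adducts, and both C7 epimers converge.

Step 16
Reactants: 24 Z-allylic bromide ester
Product: 25 bromo allylic alcohol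
Conditions: DIBAL-H (2.2 equiv), CH2Cl2, −78 °C; Rochelle salt
Reagents that add atoms: none
Why: At −78 °C DIBAL-H reduces the conjugated ester by 1,2-addition and does not displace the allylic bromide, as is known for 2-(bromomethyl)alk-2-enoates.

Step 17
Reactants: 25 bromo allylic alcohol
Product: 26 bromo TBS ether
Conditions: TBSOTf, 2,6-lutidine, CH2Cl2, −78 °C
Reagents that add atoms: tert-butyldimethylsilyl trifluoromethanesulfonate, CC(C)(C)[Si](C)(C)OS(=O)(=O)C(F)(F)F
Why: The silyl triflate with a hindered, non-nucleophilic base silylates the primary alcohol within minutes at −78 °C and avoids the N-alkylation that imidazole would suffer with the allylic bromide.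

Step 18
Reactants: 26 bromo TBS ether
Product: 27 hydroxy bromide
Conditions: DDQ, CH2Cl2/pH 7 buffer (10:1), 0 °C
Reagents that add atoms: none
Why: DDQ oxidises only the electron-rich benzylic ether and leaves silyl ethers, the allylic bromide and the trisubstituted alkenes alone.

Step 19
Reactants: 27 hydroxy bromide
Product: 29 13-membered bis-allylic ether, via sodium alkoxide 28 (not isolated)
Conditions: NaH, Bu4NI (cat.), THF, syringe-pump addition (final ≤0.002 M), rt → 45 °C
Reagents that add atoms: none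
Why: Intramolecular Williamson etherification under high dilution, a known way to close 13-membered allylic ethers: the primary allylic alkoxide displaces the primary allylic bromide at C13, E2 is impossible, SN2' at C7 is blocked by the C8 silyl ether, and the three ring-cis alkenes fold the chain.

Step 20
Reactants: 29 13-membered bis-allylic ether
Product: 31 cyclodecadienol with free C6 hydroxyl, via C6-lithio ether 30 (not isolated)
Conditions: n-BuLi (2 equiv), THF/hexane, −78 → −30 °C; aq NH4Cl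
Reagents that add atoms: none
Why: n-BuLi removes a C6 proton (α to oxygen, allylic to C4=C5) to give the α-alkoxy allyllithium 30, whose C6 bonds to C7 through a five-membered envelope transition state while the π bond moves to C11=C13 and the O–C13 bond breaks, leaving the C6 lithium alkoxide ([2,3]-Wittig rearrangement). The closest known reactions are the transannular [2,3]-Wittig ring contractions of 13-membered bis-allylic and allyl propargyl ethers to cyclodecadienols of the germacrane type. The ten-membered carbocycle therefore closes by bond formation across the existing 13-membered ring with excision of the O–C13–C11 unit, not by end-to-end cyclisation, and no other ring forms. C6 and C7 are set together: the ring-cis C7=C11 alkene (a Z-type allyl terminus) gives the syn relation of the C6 oxygen and C8, and the absolute sense follows from C8, whose hydrogen eclipses the alkene toward C13 to avoid allylic 1,3-strain so that the silyloxy group covers one face of C7 and the C9 tether brings C6 to the other. The step needs rearrangement through the C6 anion and not the C13 anion: the latter would have to bond to the fully substituted C4 and its protons sit between the branched C11 and the C8 silyl ether, while the low temperature holds back loss of the C15 silyloxide from the allyl anion and the [1,2]-shift.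

Step 21
Reactants: 31 cyclodecadienol; 32 tiglic acid
Product: 34 C6 tiglate, via mixed anhydride 33 (not isolated)
Conditions: 2,4,6-trichlorobenzoyl chloride, Et3N, toluene, rt; then 31, DMAP, rt → 40 °C
Reagents that add atoms: none
Why: In the Yamaguchi esterification DMAP delivers the less hindered tigloyl group of the mixed anhydride to the hindered secondary allylic alcohol without isomerising the E double bond of the acid.

Step 22
Reactants: 34 C6 tiglate
Product: 35 C8,C12 diol
Conditions: CSA, MeOH/CH2Cl2 (1:1), 0 °C → rt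
Reagents that add atoms: none
Why: Acid-catalysed methanolysis removes the primary allylic and the secondary TBS ether well before the bulkier TBDPS ethers are attacked, and acidic conditions avoid migration of the tigloyl group.

Step 23
Reactants: 35 C8,C12 diol
Product: 38 bis-TBDPS α-methylene lactone, via hydroxy enal 36 (not isolated), via lactol 37 (not isolated)
Conditions: activated MnO2 (excess), CH2Cl2, rt
Reagents that add atoms: none
Why: MnO2 oxidises only the allylic C12 alcohol, the C8 hydroxyl adds to the enal and the lactol is oxidised further (oxidative lactonisation of a 2-methylene-1,4-diol); C7 and C8 are untouched, so the lactone is trans-fused as set in step 20.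

Step 24
Reactants: 38 bis-TBDPS α-methylene lactone
Product: 39 target CNP0275462.1
Conditions: HF·pyridine, pyridine, THF, 0 °C → rt
Reagents that add atoms: none
Why: Pyridine-buffered HF cleaves primary TBDPS ethers without base, so the α-methylene lactone and the allylic tiglate should survive, and the C15 hydroxyl lies trans to C6 across C4=C5 so the ester cannot migrate to it.

**Compound list**

1 | (Z)-but-2-ene-1,4-diol | OC/C=C\CO | starting material
2 | (Z)-1,4-bis(4-methoxybenzyloxy)but-2-ene | COc1ccc(COC/C=C\COCc2ccc(OC)cc2)cc1 | intermediate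
3 | 3,5-bis[(4-methoxybenzyloxy)methyl]-1,2,4-trioxolane (secondary ozonide) | COc1ccc(COCC2OOC(COCc3ccc(OC)cc3)O2)cc1 | intermediate
4 | 2-(4-methoxybenzyloxy)acetaldehyde | O=CCOCc1ccc(OC)cc1 | intermediate
5 | δ-valerolactone (tetrahydro-2H-pyran-2-one) | O=C1CCCCO1 | starting material
6 | lithium enolate of δ-valerolactone | [Li+].[O-]C1=CCCCO1 | intermediate
7 | 3-[1-hydroxy-2-(4-methoxybenzyloxy)ethyl]tetrahydro-2H-pyran-2-one (diastereomer mixture) | O=C1OCCCC1C(O)COCc1ccc(OC)cc1 | intermediate
8 | methanesulfonate of aldol 7 | O=C1OCCCC1C(OS(C)(=O)=O)COCc1ccc(OC)cc1 | intermediate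
9 | (E)-3-[2-(4-methoxybenzyloxy)ethylidene]tetrahydro-2H-pyran-2-one | O=C1OCCC/C1=C\COCc1ccc(OC)cc1 | intermediate
10 | methyl (2E)-2-(3-hydroxypropyl)-4-(4-methoxybenzyloxy)but-2-enoate | OCCC/C(C(=O)OC)=C\COCc1ccc(OC)cc1 | intermediate
11 | methyl (2E)-4-(4-methoxybenzyloxy)-2-(3-oxopropyl)but-2-enoate | O=CCC/C(C(=O)OC)=C\COCc1ccc(OC)cc1 | intermediate
12 | (S)-5-(trityloxymethyl)dihydrofuran-2(3H)-one | O=C1CC[C@@H](COC(c2ccccc2)(c2ccccc2)c2ccccc2)O1 | starting material
13 | lithium enolate of lactone 12 | [Li+].[O-]C1=CC[C@@H](COC(c2ccccc2)(c2ccccc2)c2ccccc2)O1 | intermediate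
14 | methyl (2E)-2-{3-hydroxy-3-[(5S)-2-oxo-5-(trityloxymethyl)tetrahydrofuran-3-yl]propyl}-4-(4-methoxybenzyloxy)but-2-enoate (mixture at the two new centres) | O=C1O[C@H](COC(c2ccccc2)(c2ccccc2)c2ccccc2)CC1C(O)CC/C(C(=O)OC)=C\COCc1ccc(OC)cc1 | intermediate
15 | methanesulfonate of aldol 14 | O=C1O[C@H](COC(c2ccccc2)(c2ccccc2)c2ccccc2)CC1C(OS(C)(=O)=O)CC/C(C(=O)OC)=C\COCc1ccc(OC)cc1 | intermediate
16 | methyl (2E)-4-(4-methoxybenzyloxy)-2-{(3E)-3-[(5S)-2-oxo-5-(trityloxymethyl)dihydrofuran-3(2H)-ylidene]propyl}but-2-enoate | O=C1O[C@H](COC(c2ccccc2)(c2ccccc2)c2ccccc2)C/C1=C\CC/C(C(=O)OC)=C\COCc1ccc(OC)cc1 | intermediate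
17 | (2S,4E,8E)-4,8-bis(hydroxymethyl)-10-(4-methoxybenzyloxy)-1-(trityloxy)deca-4,8-dien-2-ol | C(c1ccccc1)(c1ccccc1)(c1ccccc1)OC[C@@H](O)C/C(CO)=C\CC/C(CO)=C\COCc1ccc(OC)cc1 | intermediate
18 | (2S,4E,8E)-4,8-bis[(tert-butyldiphenylsilyloxy)methyl]-10-(4-methoxybenzyloxy)-1-(trityloxy)deca-4,8-dien-2-ol | C(c1ccccc1)(c1ccccc1)(c1ccccc1)OC[C@@H](O)C/C(CO[Si](c1ccccc1)(c1ccccc1)C(C)(C)C)=C\CC/C(CO[Si](c1ccccc1)(c1ccccc1)C(C)(C)C)=C\COCc1ccc(OC)cc1 | intermediate
19 | (2S,4E,8E)-2-(tert-butyldimethylsilyloxy)-4,8-bis[(tert-butyldiphenylsilyloxy)methyl]-10-(4-methoxybenzyloxy)-1-(trityloxy)deca-4,8-diene | C(c1ccccc1)(c1ccccc1)(c1ccccc1)OC[C@@H](O[Si](C)(C)C(C)(C)C)C/C(CO[Si](c1ccccc1)(c1ccccc1)C(C)(C)C)=C\CC/C(CO[Si](c1ccccc1)(c1ccccc1)C(C)(C)C)=C\COCc1ccc(OC)cc1 | intermediate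
20 | (2S,4E,8E)-2-(tert-butyldimethylsilyloxy)-4,8-bis[(tert-butyldiphenylsilyloxy)methyl]-10-(4-methoxybenzyloxy)deca-4,8-dien-1-ol | OC[C@@H](O[Si](C)(C)C(C)(C)C)C/C(CO[Si](c1ccccc1)(c1ccccc1)C(C)(C)C)=C\CC/C(CO[Si](c1ccccc1)(c1ccccc1)C(C)(C)C)=C\COCc1ccc(OC)cc1 | intermediate
21 | (2S,4E,8E)-2-(tert-butyldimethylsilyloxy)-4,8-bis[(tert-butyldiphenylsilyloxy)methyl]-10-(4-methoxybenzyloxy)deca-4,8-dienal | O=C[C@@H](O[Si](C)(C)C(C)(C)C)C/C(CO[Si](c1ccccc1)(c1ccccc1)C(C)(C)C)=C\CC/C(CO[Si](c1ccccc1)(c1ccccc1)C(C)(C)C)=C\COCc1ccc(OC)cc1 | intermediate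
22 | methyl acrylate | C=CC(=O)OC | starting material
23 | methyl (4S,6E,10E)-4-(tert-butyldimethylsilyloxy)-6,10-bis[(tert-butyldiphenylsilyloxy)methyl]-3-hydroxy-12-(4-methoxybenzyloxy)-2-methylidenedodeca-6,10-dienoate (both C3 epimers) | C=C(C(=O)OC)C(O)[C@@H](O[Si](C)(C)C(C)(C)C)C/C(CO[Si](c1ccccc1)(c1ccccc1)C(C)(C)C)=C\CC/C(CO[Si](c1ccccc1)(c1ccccc1)C(C)(C)C)=C\COCc1ccc(OC)cc1 | intermediate
24 | methyl (2Z,4S,6E,10E)-2-(bromomethyl)-4-(tert-butyldimethylsilyloxy)-6,10-bis[(tert-butyldiphenylsilyloxy)methyl]-12-(4-methoxybenzyloxy)dodeca-2,6,10-trienoate | BrC/C(C(=O)OC)=C\[C@@H](O[Si](C)(C)C(C)(C)C)C/C(CO[Si](c1ccccc1)(c1ccccc1)C(C)(C)C)=C\CC/C(CO[Si](c1ccccc1)(c1ccccc1)C(C)(C)C)=C\COCc1ccc(OC)cc1 | intermediate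
25 | (2Z,4S,6E,10E)-2-(bromomethyl)-4-(tert-butyldimethylsilyloxy)-6,10-bis[(tert-butyldiphenylsilyloxy)methyl]-12-(4-methoxybenzyloxy)dodeca-2,6,10-trien-1-ol | BrC/C(CO)=C\[C@@H](O[Si](C)(C)C(C)(C)C)C/C(CO[Si](c1ccccc1)(c1ccccc1)C(C)(C)C)=C\CC/C(CO[Si](c1ccccc1)(c1ccccc1)C(C)(C)C)=C\COCc1ccc(OC)cc1 | intermediate
26 | tert-butyldimethylsilyl ether of 25 at the C12 oxygen | BrC/C(CO[Si](C)(C)C(C)(C)C)=C\[C@@H](O[Si](C)(C)C(C)(C)C)C/C(CO[Si](c1ccccc1)(c1ccccc1)C(C)(C)C)=C\CC/C(CO[Si](c1ccccc1)(c1ccccc1)C(C)(C)C)=C\COCc1ccc(OC)cc1 | intermediate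
27 | (2E,6E,9S,10Z)-12-bromo-9-(tert-butyldimethylsilyloxy)-11-[(tert-butyldimethylsilyloxy)methyl]-3,7-bis[(tert-butyldiphenylsilyloxy)methyl]dodeca-2,6,10-trien-1-ol | BrC/C(CO[Si](C)(C)C(C)(C)C)=C\[C@@H](O[Si](C)(C)C(C)(C)C)C/C(CO[Si](c1ccccc1)(c1ccccc1)C(C)(C)C)=C\CC/C(CO[Si](c1ccccc1)(c1ccccc1)C(C)(C)C)=C\CO | intermediate
28 | sodium alkoxide of 27 | BrC/C(CO[Si](C)(C)C(C)(C)C)=C\[C@@H](O[Si](C)(C)C(C)(C)C)C/C(CO[Si](c1ccccc1)(c1ccccc1)C(C)(C)C)=C\CC/C(CO[Si](c1ccccc1)(c1ccccc1)C(C)(C)C)=C\C[O-].[Na+] | intermediate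
29 | (3E,5S,7E,11E)-5-(tert-butyldimethylsilyloxy)-3-[(tert-butyldimethylsilyloxy)methyl]-7,11-bis[(tert-butyldiphenylsilyloxy)methyl]-1-oxacyclotrideca-3,7,11-triene (all three alkenes ring-cis; ring O between C6 and C13) | O1C/C=C(CO[Si](c2ccccc2)(c2ccccc2)C(C)(C)C)\CC/C=C(CO[Si](c2ccccc2)(c2ccccc2)C(C)(C)C)\C[C@H](O[Si](C)(C)C(C)(C)C)/C=C(CO[Si](C)(C)C(C)(C)C)\C1 | intermediate
30 | C6-lithio derivative of ether 29 (α-alkoxy allyllithium) | [Li]C1/C=C(CO[Si](c2ccccc2)(c2ccccc2)C(C)(C)C)\CC/C=C(CO[Si](c2ccccc2)(c2ccccc2)C(C)(C)C)\C[C@H](O[Si](C)(C)C(C)(C)C)/C=C(CO[Si](C)(C)C(C)(C)C)\CO1 | intermediate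
31 | (6S,7S,8S)-8,12-bis(tert-butyldimethylsilyloxy)-14,15-bis(tert-butyldiphenylsilyloxy)germacra-1(10),4,11(13)-trien-6-ol (C1=C10 and C4=C5 ring-cis) | C=C(CO[Si](C)(C)C(C)(C)C)[C@@H]1[C@@H](O[Si](C)(C)C(C)(C)C)C/C(CO[Si](c2ccccc2)(c2ccccc2)C(C)(C)C)=C\CC/C(CO[Si](c2ccccc2)(c2ccccc2)C(C)(C)C)=C\[C@@H]1O | intermediate
32 | tiglic acid, (E)-2-methylbut-2-enoic acid | C/C=C(\C)C(=O)O | starting material
33 | tiglic 2,4,6-trichlorobenzoic anhydride | C/C=C(\C)C(=O)OC(=O)c1c(Cl)cc(Cl)cc1Cl | intermediate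
34 | (6S,7S,8S)-8,12-bis(tert-butyldimethylsilyloxy)-14,15-bis(tert-butyldiphenylsilyloxy)germacra-1(10),4,11(13)-trien-6-yl (E)-2-methylbut-2-enoate | C=C(CO[Si](C)(C)C(C)(C)C)[C@@H]1[C@@H](O[Si](C)(C)C(C)(C)C)C/C(CO[Si](c2ccccc2)(c2ccccc2)C(C)(C)C)=C\CC/C(CO[Si](c2ccccc2)(c2ccccc2)C(C)(C)C)=C\[C@@H]1OC(=O)/C(C)=C/C | intermediate
35 | (6S,7R,8S)-8,12-dihydroxy-14,15-bis(tert-butyldiphenylsilyloxy)germacra-1(10),4,11(13)-trien-6-yl (E)-2-methylbut-2-enoate | C=C(CO)[C@@H]1[C@@H](O)C/C(CO[Si](c2ccccc2)(c2ccccc2)C(C)(C)C)=C\CC/C(CO[Si](c2ccccc2)(c2ccccc2)C(C)(C)C)=C\[C@@H]1OC(=O)/C(C)=C/C | intermediate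
36 | (6S,7R,8S)-8-hydroxy-12-oxo-14,15-bis(tert-butyldiphenylsilyloxy)germacra-1(10),4,11(13)-trien-6-yl (E)-2-methylbut-2-enoate (hydroxy enal) | C=C(C=O)[C@@H]1[C@@H](O)C/C(CO[Si](c2ccccc2)(c2ccccc2)C(C)(C)C)=C\CC/C(CO[Si](c2ccccc2)(c2ccccc2)C(C)(C)C)=C\[C@@H]1OC(=O)/C(C)=C/C | intermediate
37 | lactol of 36 (C12 hemiacetal with O8, either anomer) | C=C1C(O)O[C@H]2C/C(CO[Si](c3ccccc3)(c3ccccc3)C(C)(C)C)=C\CC/C(CO[Si](c3ccccc3)(c3ccccc3)C(C)(C)C)=C\[C@H](OC(=O)/C(C)=C/C)[C@H]12 | intermediate
38 | (6S,7R,8S)-14,15-bis(tert-butyldiphenylsilyloxy)-6-[(E)-2-methylbut-2-enoyloxy]germacra-1(10),4,11(13)-trien-12,8-olide (trans-fused lactone) | C=C1C(=O)O[C@H]2C/C(CO[Si](c3ccccc3)(c3ccccc3)C(C)(C)C)=C\CC/C(CO[Si](c3ccccc3)(c3ccccc3)C(C)(C)C)=C\[C@H](OC(=O)/C(C)=C/C)[C@H]12 | intermediate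
39 | CNP0275462.1, (3aR,4S,5E,9E,11aS)-6,10-bis(hydroxymethyl)-3-methylidene-2-oxo-2,3,3a,4,7,8,11,11a-octahydrocyclodeca[b]furan-4-yl (2E)-2-methylbut-2-enoate [(6S,7R,8S) in germacrane numbering] | C=C1C(=O)O[C@H]2C/C(CO)=C\CC/C(CO)=C\[C@H](OC(=O)/C(C)=C/C)[C@H]12 | target

**Step count**

Total: 24 steps. Longest linear sequence: 24 steps, from diol 1 to target 39; compounds 5, 12, 22 and 32 enter as bought materials.

**The three steps most likely to fail**

Step 20 (ring contraction). The lithiation may occur at C13 in place of C6, the C6 allyl anion may expel the C15 silyloxide before it rearranges, or C6 may reach the wrong face of C7.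

Step 14 (Morita–Baylis–Hillman reaction). Addition to the hindered aldehyde may be so slow that the amine epimerises C8 through the enol or the acrylate oligomerises. The fallback uses a masked acrylate and sets out from aldehyde 21. The lithium enolate of methyl 3-(dimethylamino)propanoate (LDA, THF, −78 °C) would add to 21 to give the amino aldol F1. Methyl iodide in THF would give the trimethylammonium iodide F2, and NaHCO3 in aqueous THF would eliminate trimethylamine to give the α-methylene ester. This returns to the route at adduct 23.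

Step 22 (removal of two TBS ethers beside two TBDPS ethers). Cleavage of the hindered secondary silyl ether at O8 may be incomplete, or the primary allylic TBDPS ethers may be lost at the same time. The fallback changes the lactone closure from an oxidative one to an acid-level one and sets out from tiglate 34:
- PPTS in MeOH would remove only the primary allylic TBS ether to give the C12 alcohol F3.
- MnO2 would give the enal F4.
- Pinnick oxidation (NaClO2, NaH2PO4, 2-methyl-2-butene, t-BuOH/H2O) would give the acrylic acid F5.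
- HF·pyridine in THF would then remove the three remaining silyl groups to give the seco hydroxy acid F6, which should lactonise under the acidic conditions or on brief treatment with a carbodiimide.

This returns to the route at target 39.

Further compounds
F1 | step 14 | methyl (4S,6E,10E)-4-(tert-butyldimethylsilyloxy)-6,10-bis[(tert-butyldiphenylsilyloxy)methyl]-2-[(dimethylamino)methyl]-3-hydroxy-12-(4-methoxybenzyloxy)dodeca-6,10-dienoate (diastereomer mixture) | CN(C)CC(C(=O)OC)C(O)[C@@H](O[Si](C)(C)C(C)(C)C)C/C(CO[Si](c1ccccc1)(c1ccccc1)C(C)(C)C)=C\CC/C(CO[Si](c1ccccc1)(c1ccccc1)C(C)(C)C)=C\COCc1ccc(OC)cc1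
F2 | step 14 | trimethylammonium iodide of F1 | C[N+](C)(C)CC(C(=O)OC)C(O)[C@@H](O[Si](C)(C)C(C)(C)C)C/C(CO[Si](c1ccccc1)(c1ccccc1)C(C)(C)C)=C\CC/C(CO[Si](c1ccccc1)(c1ccccc1)C(C)(C)C)=C\COCc1ccc(OC)cc1.[I-]
F3 | step 22 | (6S,7S,8S)-8-(tert-butyldimethylsilyloxy)-12-hydroxy-14,15-bis(tert-butyldiphenylsilyloxy)germacra-1(10),4,11(13)-trien-6-yl (E)-2-methylbut-2-enoate | C=C(CO)[C@@H]1[C@@H](O[Si](C)(C)C(C)(C)C)C/C(CO[Si](c2ccccc2)(c2ccccc2)C(C)(C)C)=C\CC/C(CO[Si](c2ccccc2)(c2ccccc2)C(C)(C)C)=C\[C@@H]1OC(=O)/C(C)=C/C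
F4 | step 22 | (6S,7S,8S)-8-(tert-butyldimethylsilyloxy)-12-oxo-14,15-bis(tert-butyldiphenylsilyloxy)germacra-1(10),4,11(13)-trien-6-yl (E)-2-methylbut-2-enoate | C=C(C=O)[C@@H]1[C@@H](O[Si](C)(C)C(C)(C)C)C/C(CO[Si](c2ccccc2)(c2ccccc2)C(C)(C)C)=C\CC/C(CO[Si](c2ccccc2)(c2ccccc2)C(C)(C)C)=C\[C@@H]1OC(=O)/C(C)=C/C
F5 | step 22 | (6S,7S,8S)-8-(tert-butyldimethylsilyloxy)-14,15-bis(tert-butyldiphenylsilyloxy)-6-[(E)-2-methylbut-2-enoyloxy]germacra-1(10),4,11(13)-trien-12-oic acid | C=C(C(=O)O)[C@@H]1[C@@H](O[Si](C)(C)C(C)(C)C)C/C(CO[Si](c2ccccc2)(c2ccccc2)C(C)(C)C)=C\CC/C(CO[Si](c2ccccc2)(c2ccccc2)C(C)(C)C)=C\[C@@H]1OC(=O)/C(C)=C/C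
F6 | step 22 | (6S,7R,8S)-8,14,15-trihydroxy-6-[(E)-2-methylbut-2-enoyloxy]germacra-1(10),4,11(13)-trien-12-oic acid | C=C(C(=O)O)[C@@H]1[C@@H](O)C/C(CO)=C\CC/C(CO)=C\[C@@H]1OC(=O)/C(C)=C/C
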